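## Plan

- **Feature.** Numbering: rings A and B are C1–C10, the chain is C11–C16, C24 is the CH2OH carbon on C13, and the butenolide ring is C17, C18, C19 (C=O) and C25. The oxygenated carbons C24 and C16 lie 1,5 to each other across the Z C13=C14 alkene. The chain C24–C13=C14–C15–C16 is therefore a C24–C15–C16 1,3-dicarbonyl with two alkyne carbons inserted into its C24–C15 bond.
- **Cuts.** The butenolide ring goes back to a 3-furyl ring, and the two carbinols go back to a C24 aldehyde and a C16 ketone. C13–C24 and C14–C15 are then cut together (C15–C24 restored) to a terminal alkyne and a furyl formyl ketone. Last, C12–C13 is cut (acetylide plus bromide) and C15–C24 is cut (Claisen).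
- **Forward.** Rings A and B are bought with (+)-sclareolide. Its lactone ring is opened to the C8=C9 alkene and the chain is grown to C14. The alkyne is joined to the furyl C3 unit through a transient cyclobutene that opens at once, and the furan ring becomes the butenolide ring at the end.
- **Stereochemistry.** C5 and C10 come from sclareolide, the Z alkene comes from the four-membered ring of the photoadduct, and 16R comes from Noyori transfer hydrogenation with the (R,R) catalyst.

Key step: step 6

Remark on the chemistry: the SMILES is read as 5S,10S (the sclareolide series), 13Z and 16R. In the names below, "octalinyl" means (4aS,8aS)-2,5,5,8a-tetramethyl-3,4,4a,5,6,7,8,8a-octahydronaphthalen-1-yl, that is rings A and B with the C8=C9 alkene, the 10β-methyl group and the 5α-hydrogen.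

## Route

Step 1
Reactants: 1 (+)-sclareolide
Product: 2 methyl 2-(octalinyl)acetate
Conditions: H2SO4 (cat.), MeOH, reflux, equilibrating
Reagents that add atoms: methanol, CO
Why: Acid-catalysed lactone methanolysis with E1 loss of the tertiary C8 oxygen (Fischer esterification plus dehydration), in which the alkene settles under equilibration in the tetrasubstituted C8=C9 position, C9 gives up its stereocentre on purpose, and C5 and C10 are untouched.

Step 2
Reactants: 2 methyl 2-(octalinyl)acetate
Product: 3 2-(octalinyl)ethanol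
Conditions: LiAlH4, Et2O, 0 °C; aq NaOH work-up
Reagents that add atoms: none
Why: Standard LiAlH4 ester reduction, in which the isolated tetrasubstituted alkene is inert and the basic work-up avoids acid-induced closure of the homoallylic alcohol onto C8.

Step 3
Reactants: 3 2-(octalinyl)ethanol
Product: 4 2-(octalinyl)ethyl bromide
Conditions: CBr4, PPh3, CH2Cl2, 0 °C
Reagents that add atoms: carbon tetrabromide, BrC(Br)(Br)Br
Why: Appel reaction, an SN2 displacement of the alkoxyphosphonium ion at primary C12 under neutral conditions, so that no C8 cation and no cyclic ether can arise.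

Step 4
Reactants: 4 2-(octalinyl)ethyl bromide
Product: 5 4-(octalinyl)but-1-yne
Conditions: LiC≡CH·H2N(CH2)2NH2, DMSO, 10 °C → rt
Reagents that add atoms: lithium acetylide (as its ethylenediamine complex), [Li+].[C-]#C
Why: SN2 alkylation of an acetylide with a primary bromide in a dipolar aprotic solvent, which forms C12–C13 and favours substitution over E2 at the allylic C11 hydrogens.

Step 5
Reactants: 6 3-acetylfuran; 7 ethyl formate
Product: 9 (Z)-3-hydroxy-1-(furan-3-yl)prop-2-en-1-one, via sodium enolate 8 (not isolated)
Conditions: NaH, HCO2Et, Et2O, 0 °C → rt; cold 1 M HCl, Et2O extraction, used at once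
Reagents that add atoms: none
Why: Crossed Claisen condensation (formylation) of a methyl ketone with the non-enolisable ethyl formate, driven by formation of the stabilised enolate 8; cold acidification gives the hydrogen-bonded Z-enol, which is used directly because aroylacetaldehydes self-condense on standing.

Step 6
Reactants: 5 4-(octalinyl)but-1-yne; 9 (Z)-3-hydroxy-1-(furan-3-yl)prop-2-en-1-one
Product: 11 (Z)-5-(furan-3-yl)-5-oxo-2-[2-(octalinyl)ethyl]pent-2-enal, via cyclobutenol photoadduct 10 (not isolated)
Conditions: hν (medium-pressure Hg lamp, Pyrex, λ > 295 nm), 9 in excess and added in portions, degassed cyclohexane–CH2Cl2, Ar, 5 °C; stopped while 9 still takes up the light; cold concentration, crude used at once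
Reagents that add atoms: none
Why: Proposed new method: light absorbed by the planar, hydrogen-bonded six-membered chelate of 9 (which cannot shed its energy by C=C rotation as an open-chain enone would) should lead to an enone-type triplet whose α-carbon C15 bonds to the unhindered terminal alkyne carbon C14, leaving an oxygen-stabilised radical at C24 and a vinyl radical at C13. After spin inversion these two centres recombine, so the only ring of the step, the cyclobutene C24–C13=C14–C15 of 10, is closed by 1,4-biradical collapse as the second bond of a stepwise [2+2] cycloaddition. Compound 10 is a strained β-hydroxy ketone, so retro-aldol scission of C15–C24 through its O–H···O=C16 bridge should follow without further light, and α-protonation of the resulting dienol at C15 gives 11, in which C24 and C15, former neighbours in a four-membered ring, can only stand cis on C13=C14 (Z). The closest known reaction types are the de Mayo reaction of enolised 1,3-dicarbonyl compounds with alkenes and the [2+2] photocycloaddition of enones to alkynes giving cyclobutenes, whose combination on a formyl ketone is not established. The two stereocentres of 10 (C15 and C24) are not controlled and need not be, since cleavage turns them into a CH2 and a CHO group and 11 gains no stereocentre. Three selectivities are required: reaction through the hydroxymethylene tautomer, expected because it keeps the furoyl C=O conjugated and offers a C15=C24 bond that carries only H and OH; head-to-tail orientation, expected from pairing of the alkyl-bearing alkyne carbon C13 with the donor-substituted β-carbon C24; and attack on the alkyne instead of C8=C9 or the furan, expected from the shielding of the tetrasubstituted alkene by quaternary C10 and from the acyl deactivation of the furan.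

Step 7
Reactants: 11 (Z)-5-(furan-3-yl)-5-oxo-2-[2-(octalinyl)ethyl]pent-2-enal
Product: 12 (Z)-1-(furan-3-yl)-4-(hydroxymethyl)-6-(octalinyl)hex-3-en-1-one
Conditions: Zn(BH4)2, Et2O–DME, −20 °C; pH 7 buffer; NaHCO3 wash (takes out surplus 9)
Reagents that add atoms: none
Why: Chemoselective 1,2-reduction with neutral Zn(BH4)2, a reagent known to take conjugated aldehydes ahead of conjugated (here furyl) ketones and too weakly basic to deprotonate the doubly activated C15 methylene, so that the position and Z geometry of C13=C14 are kept.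

Step 8
Reactants: 12 (Z)-1-(furan-3-yl)-4-(hydroxymethyl)-6-(octalinyl)hex-3-en-1-one
Product: 13 (1R,3Z)-1-(furan-3-yl)-4-(hydroxymethyl)-6-(octalinyl)hex-3-en-1-ol
Conditions: RuCl(p-cymene)[(R,R)-TsDPEN] (cat.), HCO2H–Et3N (5:2), EtOAc, 0 °C → rt
Reagents that add atoms: none
Why: Noyori asymmetric transfer hydrogenation, in whose six-membered outer-sphere transition state the furan takes the aryl position next to the p-cymene ligand (CH/π attraction), so that the (R,R) catalyst delivers hydride to the face giving the 16R carbinol as it does for aryl alkyl ketones, while the weakly acidic medium leaves C15, both alkenes and the free alcohol alone.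

Step 9
Reactants: 13 (1R,3Z)-1-(furan-3-yl)-4-(hydroxymethyl)-6-(octalinyl)hex-3-en-1-ol
Product: 15 5-hydroxy-4-[(1R,3Z)-1-hydroxy-4-(hydroxymethyl)-6-(octalinyl)hex-3-en-1-yl]furan-2(5H)-one (C25 epimers), via furan endoperoxide 14 (not isolated)
Conditions: O2, tetraphenylporphyrin (cat.), visible light, i-Pr2NEt, CH2Cl2, −78 °C, stopped at full furan consumption; → rt; dilute oxalic acid wash
Reagents that add atoms: oxygen (used as singlet oxygen), O=O
Why: [4+2] cycloaddition of singlet oxygen to the furan followed by a Kornblum–DeLaMare-type fragmentation, in which the hindered amine removes the less shielded bridgehead hydrogen at C19 and so places C=O at C19 and the hemiacetal at C25, while at −78 °C the furan should outrun the ene reaction of the shielded C8=C9 and the hydroxyl-deactivated C13=C14 alkenes; C25 forms as an inconsequential epimer mixture.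

Step 10
Reactants: 15 5-hydroxy-4-[(1R,3Z)-1-hydroxy-4-(hydroxymethyl)-6-(octalinyl)hex-3-en-1-yl]furan-2(5H)-one
Product: 17 4-[(1R,3Z)-1-hydroxy-4-(hydroxymethyl)-6-(octalinyl)hex-3-en-1-yl]furan-2(5H)-one (CNP0224983.2), via ring-opened hydroxy acid 16 (not isolated)
Conditions: NaBH4, EtOH, 0 °C; then 1 M HCl to pH 3
Reagents that add atoms: none
Why: Borohydride reduction of the ring-opened aldehyde form of the lactol and acid-induced relactonisation of the γ-hydroxy acid whose CH2OH is cis to CO2H, the standard conversion of a γ-hydroxybutenolide into a butenolide, which removes the C25 stereocentre and leaves C16 and all alkenes untouched.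

## Compound list

1 | (+)-sclareolide, (3aR,5aS,9aS,9bR)-3a,6,6,9a-tetramethyldecahydronaphtho[2,1-b]furan-2(1H)-one | C[C@]12OC(=O)C[C@@H]1[C@@]1(C)CCCC(C)(C)[C@@H]1CC2 | starting material
2 | methyl 2-(octalinyl)acetate | CC1=C(CC(=O)OC)[C@@]2(C)CCCC(C)(C)[C@@H]2CC1 | intermediate
3 | 2-(octalinyl)ethanol | CC1=C(CCO)[C@@]2(C)CCCC(C)(C)[C@@H]2CC1 | intermediate
4 | 2-(octalinyl)ethyl bromide | CC1=C(CCBr)[C@@]2(C)CCCC(C)(C)[C@@H]2CC1 | intermediate
5 | 4-(octalinyl)but-1-yne | CC1=C(CCC#C)[C@@]2(C)CCCC(C)(C)[C@@H]2CC1 | intermediate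
6 | 3-acetylfuran | CC(=O)c1ccoc1 | starting material
7 | ethyl formate | CCOC=O | starting material
8 | sodium (Z)-3-(furan-3-yl)-3-oxoprop-1-en-1-olate | [Na+].[O-]/C=C\C(=O)c1ccoc1 | intermediate
9 | (Z)-3-hydroxy-1-(furan-3-yl)prop-2-en-1-one (chelated enol of 3-(furan-3-yl)-3-oxopropanal) | O/C=C\C(=O)c1ccoc1 | intermediate
10 | furan-3-yl 4-hydroxy-3-[2-(octalinyl)ethyl]cyclobut-2-en-1-yl ketone (C15 and C24 undefined) | CC1=C(CCC3=CC(C(=O)c4ccoc4)C3O)[C@@]2(C)CCCC(C)(C)[C@@H]2CC1 | intermediate
11 | (Z)-5-(furan-3-yl)-5-oxo-2-[2-(octalinyl)ethyl]pent-2-enal | CC1=C(CC/C(C=O)=C/CC(=O)c2ccoc2)[C@@]2(C)CCCC(C)(C)[C@@H]2CC1 | intermediate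
12 | (Z)-1-(furan-3-yl)-4-(hydroxymethyl)-6-(octalinyl)hex-3-en-1-one | CC1=C(CC/C(CO)=C/CC(=O)c2ccoc2)[C@@]2(C)CCCC(C)(C)[C@@H]2CC1 | intermediate
13 | (1R,3Z)-1-(furan-3-yl)-4-(hydroxymethyl)-6-(octalinyl)hex-3-en-1-ol | CC1=C(CC/C(=C/C[C@@H](O)c2ccoc2)CO)[C@@]2(C)CCCC(C)(C)[C@@H]2CC1 | intermediate
14 | 2,3,7-trioxabicyclo[2.2.1]hept-5-ene (furan endoperoxide) carrying the (1R,3Z) side chain on C5 | CC1=C(CC/C(=C/C[C@@H](O)C3=CC4OOC3O4)CO)[C@@]2(C)CCCC(C)(C)[C@@H]2CC1 | intermediate
15 | 5-hydroxy-4-[(1R,3Z)-1-hydroxy-4-(hydroxymethyl)-6-(octalinyl)hex-3-en-1-yl]furan-2(5H)-one (C25 epimers) | CC1=C(CC/C(=C/C[C@@H](O)C2=CC(=O)OC2O)CO)[C@@]2(C)CCCC(C)(C)[C@@H]2CC1 | intermediate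
16 | (2E)-4-hydroxy-3-[(1R,3Z)-1-hydroxy-4-(hydroxymethyl)-6-(octalinyl)hex-3-en-1-yl]but-2-enoic acid (CH2OH cis to CO2H) | CC1=C(CC/C(=C/C[C@@H](O)/C(CO)=C/C(=O)O)CO)[C@@]2(C)CCCC(C)(C)[C@@H]2CC1 | intermediate
17 | 4-[(1R,3Z)-1-hydroxy-4-(hydroxymethyl)-6-(octalinyl)hex-3-en-1-yl]furan-2(5H)-one, CNP0224983.2 | CC1=C(CC/C(=C/C[C@@H](O)C2=CC(=O)OC2)CO)[C@@]2(C)CCCC(C)(C)[C@@H]2CC1 | target

## Step count and risks

Total step count: 10. Longest linear sequence: 9 (steps 1–4 and 6–10, from (+)-sclareolide).

**Step 6 (new method).**
- The excited chelate may decay by proton transfer and rotamerisation faster than an unactivated alkyne can intercept it.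
- The partners may combine head-to-head or through the other enol tautomer.
- Cycloaddition may occur at C8=C9 or at the furan.
- The product may undergo secondary photochemistry, either light-driven Z to E isomerisation or an acyl shift of the β,γ-unsaturated ketone.

The fallback is a silicon-tethered ring-closing metathesis built from known reactions. It sets out from 4 and comes back at 13.
- Bromide 4 is turned with Mg in THF into the Grignard reagent F1.
- F1 adds under CuI catalysis to the internal carbon of the bromomagnesium alkoxide of propargyl alcohol (carbomagnesiation) and gives the 2-substituted allylic alcohol F2.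
- Brown allylation of commercial furan-3-carbaldehyde with (+)-Ipc2B(allyl), the reagent from (−)-α-pinene, gives (R)-1-(furan-3-yl)but-3-en-1-ol F3, which carries C14–C16 and the 16R centre.
- Ph2SiCl2 and Et3N convert it into the chlorosilane F4, which takes up F2 to give the mixed bis(alkoxy)silane F5.
- The second-generation Grubbs catalyst RuCl2(=CHPh)(PCy3)(H2IMes) in refluxing CH2Cl2 closes the eight-membered cyclic siloxane F6. Its ring forces C24 and C15 cis on C13=C14.
- Bu4NF releases diol 13.

**Step 7.**
- A proton may shift along the C24–C16 vinylogous dicarbonyl, with loss of the position and geometry of the alkene.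
- Cyclodehydration of the ene-dicarbonyl may occur.
- Hydride may also be delivered to the furyl ketone without facial control.

The fallback gives up chemoselectivity and repairs C16 afterwards. It sets out from 11 and comes back at 13.
- The cold photolysate is treated directly with excess i-Bu2AlH at −78 °C, which outruns tautomerisation and gives the C16-epimeric diol F7.
- TBSCl and imidazole at low temperature silylate only the primary alcohol to give the silyl ether F8.
- Buffered Dess–Martin periodinane gives the silyl ether ketone F9, which has neither an aldehyde nor a free hydroxyl able to form a hemiketal.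
- Transfer hydrogenation with RuCl(p-cymene)[(R,R)-TsDPEN] as in step 8 gives the 16R silyl ether carbinol F10.
- Bu4NF gives 13.

**Step 9.**
- Ene oxidation of the electron-rich C8=C9 alkene (or of C13=C14) may compete with the furan cycloaddition.
- Regiocontrol may erode in the base-induced opening of the endoperoxide.

The fallback avoids singlet oxygen altogether and replaces steps 9 and 10. It sets out from 13 and comes back at 17.
- C–H borylation with [Ir(OMe)(cod)]2, 4,4'-di-tert-butyl-2,2'-bipyridine and excess B2pin2 takes the least hindered α-position C19 of the furan. The hydroxyls travel as transient borate esters that methanol cleaves, and the product is the furan-2-boronate F11.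
- NaBO3·4H2O in aqueous THF, which leaves unactivated alkenes alone, gives the 2-hydroxyfuran F12.
- F12 tautomerises by protonation at C25, finished with a trace of Et3N, to the conjugated butenolide 17.

## Further compounds

F1 | step 6 | 2-(octalinyl)ethylmagnesium bromide | CC1=C(CC[Mg]Br)[C@@]2(C)CCCC(C)(C)[C@@H]2CC1
F2 | step 6 | 2-methylidene-4-(octalinyl)butan-1-ol | CC1=C(CCC(=C)CO)[C@@]2(C)CCCC(C)(C)[C@@H]2CC1
F3 | step 6 | (R)-1-(furan-3-yl)but-3-en-1-ol | C=CC[C@@H](O)c1ccoc1
F4 | step 6 | chloro[(R)-1-(furan-3-yl)but-3-enyloxy]diphenylsilane | C=CC[C@@H](O[Si](Cl)(c1ccccc1)c1ccccc1)c1ccoc1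
F5 | step 6 | [(R)-1-(furan-3-yl)but-3-enyloxy][2-methylidene-4-(octalinyl)butoxy]diphenylsilane | CC1=C(CCC(=C)CO[Si](c3ccccc3)(c3ccccc3)O[C@H](CC=C)c3ccoc3)[C@@]2(C)CCCC(C)(C)[C@@H]2CC1
F6 | step 6 | eight-membered (Z)-1,3-dioxa-2-silacyclooct-5-ene, 2,2-diphenyl, (R)-furan-3-yl on C16, 2-(octalinyl)ethyl on C13 | CC1=C(CC/C3=C/C[C@H](c4ccoc4)O[Si](c4ccccc4)(c4ccccc4)OC3)[C@@]2(C)CCCC(C)(C)[C@@H]2CC1
F7 | step 7 | (Z)-1-(furan-3-yl)-4-(hydroxymethyl)-6-(octalinyl)hex-3-en-1-ol, both C16 epimers | CC1=C(CC/C(=C/CC(O)c2ccoc2)CO)[C@@]2(C)CCCC(C)(C)[C@@H]2CC1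
F8 | step 7 | (Z)-4-[(tert-butyldimethylsilyloxy)methyl]-1-(furan-3-yl)-6-(octalinyl)hex-3-en-1-ol, both C16 epimers | CC1=C(CC/C(=C/CC(O)c2ccoc2)CO[Si](C)(C)C(C)(C)C)[C@@]2(C)CCCC(C)(C)[C@@H]2CC1
F9 | step 7 | (Z)-4-[(tert-butyldimethylsilyloxy)methyl]-1-(furan-3-yl)-6-(octalinyl)hex-3-en-1-one | CC1=C(CC/C(=C/CC(=O)c2ccoc2)CO[Si](C)(C)C(C)(C)C)[C@@]2(C)CCCC(C)(C)[C@@H]2CC1
F10 | step 7 | (1R,3Z)-4-[(tert-butyldimethylsilyloxy)methyl]-1-(furan-3-yl)-6-(octalinyl)hex-3-en-1-ol | CC1=C(CC/C(=C/C[C@@H](O)c2ccoc2)CO[Si](C)(C)C(C)(C)C)[C@@]2(C)CCCC(C)(C)[C@@H]2CC1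
F11 | step 9 | (1R,3Z)-4-(hydroxymethyl)-6-(octalinyl)-1-[5-(4,4,5,5-tetramethyl-1,3,2-dioxaborolan-2-yl)furan-3-yl]hex-3-en-1-ol | CC1=C(CC/C(=C/C[C@@H](O)c2coc(B3OC(C)(C)C(C)(C)O3)c2)CO)[C@@]2(C)CCCC(C)(C)[C@@H]2CC1
F12 | step 9 | 4-[(1R,3Z)-1-hydroxy-4-(hydroxymethyl)-6-(octalinyl)hex-3-en-1-yl]furan-2-ol | CC1=C(CC/C(=C/C[C@@H](O)c2coc(O)c2)CO)[C@@]2(C)CCCC(C)(C)[C@@H]2CC1
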